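**Retrosynthetic overview**

1. The target is the isovanillate of a cis-fused bicyclo[5.3.0]decene diol, numbered C1 (angular-methyl quaternary carbon), C2–C3, C4 (isopropyl carbinol), C5 (ring-fusion CH), C6 (acyloxy CH), C7=C8 (methyl on C8), C9, C10; the ester C6–O bond and the two Si–O bonds are made or broken last, and C6–OH comes from hydride reduction of the C6 enone.
2. The plan rests on this feature: the C1 methyl, C1–C6 and the isopropyl group with the C4 carbinol centre are the ten carbons of ring-opened (S)-terpinen-4-ol (ring A, C1–C5, by ozonolysis/aldol ring contraction), and C7–C10 with the C8 methyl are one prenyl unit.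
3. Key disconnection: the C6–C7 bond of the seven-membered ring, traced back by a photochemical 1,3-acyl shift to a cis-diquinane ketone in which C6 is bonded to C9 and C9 carries an isopropenyl group (C8, C7 and the methyl).
4. The diquinane ketone ring (C1, C5, C6, C9, C10) is disconnected at C6–C9 (carbonyl-ene closure of a C6 aldehyde onto the prenyl alkene) and at C1–C10 (anionic oxy-Cope shift of the prenyl Grignard adduct of the cyclopentene carbaldehyde).
5. Ring order: ring A (from terpinen-4-ol), then the five-membered ketone ring, then its two-carbon expansion to the seven-membered ring.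

Key step: step 10

Remark: commercial (S)-(+)-terpinen-4-ol is assumed to have the optical purity wanted for the target; its C4 centre is never broken in the route. The atom numbers C1–C10 defined above are used for all intermediates.

**Route**

Step 1
Reactants: 1 (S)-terpinen-4-ol
Product: 2 (S)-terpinen-4-yl triethylsilyl ether
Conditions: TESOTf, 2,6-lutidine, CH2Cl2, 0 °C
Reagents that add atoms: triethylsilyl trifluoromethanesulfonate, CC[Si](CC)(CC)OS(=O)(=O)C(F)(F)F
Why: Silyl triflate with a hindered pyridine base silylates the tertiary alcohol; the ether stops hemiketal formation after ozonolysis and makes the C4 oxygen a poor leaving group for step 3.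

Step 2
Reactants: 2 (S)-terpinen-4-yl triethylsilyl ether
Product: 4 (S)-6-oxo-3-(propan-2-yl)-3-(triethylsilyloxy)heptanal, via ozonide 3 (not isolated)
Conditions: O3, CH2Cl2, −78 °C; then PPh3, −78 °C to rt
Reagents that add atoms: ozone, [O-][O+]=O
Why: Ozonolysis with reductive work-up cleaves the only alkene into the methyl ketone (C1) and the aldehyde (C6) without touching C4.

Step 3
Reactants: 4 (S)-6-oxo-3-(propan-2-yl)-3-(triethylsilyloxy)heptanal
Product: 6 (R)-2-methyl-5-(propan-2-yl)-5-(triethylsilyloxy)cyclopent-1-ene-1-carbaldehyde, via aldol adduct 5 (not isolated)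
Conditions: piperidine (0.3 equiv), AcOH (0.3 equiv), toluene, 60 °C
Reagents that add atoms: none
Why: Amine-catalysed intramolecular aldol condensation: the enamine of the aldehyde (C5) adds to the methyl ketone (C1) in a five-membered closure and the new tertiary aldol hydroxyl is lost to give the tetrasubstituted enal, while the bulky, weakly basic C4 silyloxy group is not eliminated.

Step 4
Reactants: 6 (R)-2-methyl-5-(propan-2-yl)-5-(triethylsilyloxy)cyclopent-1-ene-1-carbaldehyde; 7 1-chloro-3-methylbut-2-ene
Product: 9 2,2-dimethyl-1-[2-methyl-5-(propan-2-yl)-5-(triethylsilyloxy)cyclopent-1-en-1-yl]but-3-en-1-ol (both C6 epimers, used together), via prenylmagnesium chloride 8 (not isolated)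
Conditions: 7, Mg, THF, 0 °C; then 6, THF, −78 to 0 °C; aq NH4Cl
Reagents that add atoms: none
Why: Grignard 1,2-addition in which the prenyl reagent reacts through its substituted terminus (cyclic allyl transposition), giving the 3-hydroxy-1,5-diene needed for step 6; the C6 centre is lost again there, so its configuration does not matter.

Step 5
Reactants: 9 silyl-protected dienol
Product: 10 2-(1-hydroxy-2,2-dimethylbut-3-en-1-yl)-3-methyl-1-(propan-2-yl)cyclopent-2-en-1-ol
Conditions: TBAF, THF, 0 °C to rt
Reagents that add atoms: none
Why: Fluoride cleavage of the Si–O bond frees the C4 hydroxyl, because a C4 silyl ether would be expelled from the enolate formed in step 6 (β-elimination) or would shuttle silicon to the C6 alkoxide, whereas a C4 alkoxide can do neither.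

Step 6
Reactants: 10 diol
Product: 13 2-hydroxy-5-methyl-5-(3-methylbut-2-en-1-yl)-2-(propan-2-yl)cyclopentane-1-carbaldehyde (formyl, C4–OH and prenyl on one face; H5, C1 methyl and isopropyl on the other), via dipotassium enolate alkoxide 11 (not isolated), via C5-epimeric hydroxy aldehyde 12 (not isolated)
Conditions: KH (3 equiv), 18-crown-6 (3 equiv), THF, 0 °C to rt; AcOH, THF, −78 °C; then Et3N, MeOH, rt
Reagents that add atoms: none
Why: Anionic oxy-Cope [3,3] rearrangement of the bis-alkoxide: the breaking C6–CMe2 bond must stand perpendicular to the ring and should take the face syn to the small C4 oxygen and anti to the isopropyl group, which sets the quaternary C1 (prenyl CH2 cis to O4); after protonation, amine equilibration of the enolisable aldehyde should set C5 with the formyl group trans to isopropyl and hydrogen-bonded to the cis C4 hydroxyl.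

Step 7
Reactants: 13 cis hydroxy aldehyde
Product: 14 5-methyl-5-(3-methylbut-2-en-1-yl)-2-(propan-2-yl)-2-(triethylsilyloxy)cyclopentane-1-carbaldehyde (same configuration)
Conditions: TESOTf, 2,6-lutidine, CH2Cl2, −78 to 0 °C
Reagents that add atoms: triethylsilyl trifluoromethanesulfonate, CC[Si](CC)(CC)OS(=O)(=O)C(F)(F)F
Why: Low-temperature silylation of the tertiary alcohol leaves the hindered aldehyde untouched and protects the β-hydroxy carbonyl unit from retro-aldol cleavage in the Lewis acid, photochemical and base steps that follow.

Step 8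
Reactants: 14 silyl-protected aldehyde
Product: 15 cis-fused 3a-methyl-2-(prop-1-en-2-yl)-6-(propan-2-yl)-6-(triethylsilyloxy)octahydropentalen-1-ol (route numbering: C6–OH, isopropenyl on C9; C6 and C9 as formed)
Conditions: Me2AlCl (2 equiv), CH2Cl2, −78 to −20 °C; aq potassium sodium tartrate
Reagents that add atoms: none
Why: Type 1 intramolecular carbonyl-ene reaction: the Lewis acid activates the aldehyde, C9 of the prenyl alkene bonds to C6 and a methyl hydrogen is transferred, closing the five-membered ring, which can only form cis-fused; the new C6 and C9 centres are removed in steps 9 and 10.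

Step 9
Reactants: 15 diquinane alcohol
Product: 16 cis-fused 3a-methyl-2-(prop-1-en-2-yl)-6-(propan-2-yl)-6-(triethylsilyloxy)hexahydropentalen-1(2H)-one (C6 ketone, isopropenyl on C9, exo epimer drawn)
Conditions: Dess–Martin periodinane, NaHCO3, CH2Cl2, 0 °C to rt
Reagents that add atoms: none
Why: Dess–Martin oxidation of the secondary alcohol under buffered, neutral conditions keeps the isopropenyl alkene out of conjugation; C9 is an epimerisable α-centre whose configuration is of no consequence.

Step 10
Reactants: 16 cis-diquinane 2-isopropenyl ketone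
Product: 17 cis-fused hydroazulen-6-one with C8=C9 alkene (6,8a-dimethyl-3-(propan-2-yl)-3-(triethylsilyloxy)-2,3,3a,5,8,8a-hexahydroazulen-4(1H)-one)
Conditions: hν (300 nm, Pyrex), degassed benzene (0.01 M), rt, to the photostationary state; recovered 16 re-irradiated
Reagents that add atoms: none
Why: Direct n→π* excitation of the β,γ-unsaturated ketone leads from the singlet state to Norrish type 1 cleavage of the allylic C6–C9 bond, and the acyl/2-methylallyl radical pair recombines in the solvent cage at the far allyl terminus C7, a net 1,3-acyl shift that moves the alkene to C8=C9. The closest known reaction type is the photochemical 1,3-acyl shift of 2-alkenylcycloalkanones, a known two-carbon ring expansion. The seven-membered ring (C1, C5, C6, C7, C8, C9, C10) closes by this radical-pair recombination, formally a 7-endo bonding of the acyl carbon to the exocyclic CH2 of the isopropenyl group. No stereocentre is formed: C9 becomes sp2, and C1, C4 and C5 lie outside the reacting unit, so the cis ring fusion is carried over. The step needs cleavage on the C9 side and not the C5 side, and the singlet path and not the triplet oxa-di-π-methane path; allyl stabilisation of the C6–C9 fragment and unsensitised irradiation in benzene secure both. Because 17 is itself a β,γ-enone the shift is reversible, so the mixture is taken to the photostationary state and 16 is recycled.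

Step 11
Reactants: 17 β,γ-unsaturated hydroazulenone
Product: 18 cis-fused conjugated enone (C6 ketone, C7=C8)
Conditions: DBU (0.5 equiv), CH2Cl2, rt
Reagents that add atoms: none
Why: Base-mediated conjugation: DBU removes the doubly activated C7 proton and the dienolate is reprotonated at C9; C5, flanked by two quaternary carbons, should not be deprotonated under these mild conditions, so the cis fusion and the C4 silyl ether stay.

Step 12
Reactants: 18 conjugated enone
Product: 19 cis-fused allylic alcohol (C6–OH trans to H5, cis to the C4 oxygen)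
Conditions: NaBH4, CeCl3·7H2O, MeOH, −40 °C
Reagents that add atoms: none
Why: Luche 1,2-reduction; hydride should add to C6 from the convex face (the face of H5 and the angular methyl), away from ring A and its C4 silyloxy group folded under the other face, which sets C6 as in the target.

Step 13
Reactants: 20 isovanillic acid
Product: 22 3-(tert-butyldimethylsilyloxy)-4-methoxybenzoic acid, via bis-silylated acid 21 (not isolated)
Conditions: TBSCl (2.5 equiv), imidazole, DMF, rt; then AcOH, THF, H2O, rt
Reagents that add atoms: tert-butyldimethylsilyl chloride, CC(C)(C)[Si](C)(C)Cl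
Why: Silylation of both acidic groups followed by selective hydrolysis of the far more labile silyl ester leaves the phenol protected, so the acid cannot acylate itself in step 14.

Step 14
Reactants: 19 allylic alcohol; 22 3-(tert-butyldimethylsilyloxy)-4-methoxybenzoic acid
Product: 24 bis-silylated ester (C6 3-(tert-butyldimethylsilyloxy)-4-methoxybenzoate of 19), via mixed anhydride 23 (not isolated)
Conditions: 2,4,6-trichlorobenzoyl chloride, Et3N, toluene, rt; then 19, DMAP, toluene, rt to 50 °C
Reagents that add atoms: none
Why: Yamaguchi esterification: DMAP attacks the unhindered aroyl carbonyl of the mixed anhydride and the acylpyridinium ion acylates the hindered secondary C6 hydroxyl with retention, the C4 oxygen being silylated.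

Step 15
Reactants: 24 bis-silylated ester
Product: 25 (3R,3aS,4R,8aR)-3-hydroxy-6,8a-dimethyl-3-(propan-2-yl)-1,2,3,3a,4,7,8,8a-octahydroazulen-4-yl 3-hydroxy-4-methoxybenzoate (CNP0210850.1)
Conditions: TBAF, AcOH, THF, 0 °C to rt
Reagents that add atoms: none
Why: Buffered fluoride cleaves the aryl silyl ether and the tertiary triethylsilyl ether in one operation, and the acetic acid buffer keeps the allylic ester from hydrolysis or acyl migration.

**Compound list**

1 | (S)-terpinen-4-ol, (S)-4-methyl-1-(propan-2-yl)cyclohex-3-en-1-ol | CC1=CC[C@](O)(C(C)C)CC1 | starting material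
2 | (S)-terpinen-4-yl triethylsilyl ether | CC1=CC[C@](O[Si](CC)(CC)CC)(C(C)C)CC1 | intermediate
3 | ozonide (1,2,4-trioxolane) of 2, diastereomer mixture, not isolated | CC12OOC(O1)C[C@](O[Si](CC)(CC)CC)(C(C)C)CC2 | intermediate
4 | (S)-6-oxo-3-(propan-2-yl)-3-(triethylsilyloxy)heptanal | CC(=O)CC[C@@](O[Si](CC)(CC)CC)(C(C)C)CC=O | intermediate
5 | aldol adduct, 2-hydroxy-2-methyl-5-(propan-2-yl)-5-(triethylsilyloxy)cyclopentane-1-carbaldehyde, not isolated | O=CC1C(C)(O)CC[C@@]1(O[Si](CC)(CC)CC)C(C)C | intermediate
6 | (R)-2-methyl-5-(propan-2-yl)-5-(triethylsilyloxy)cyclopent-1-ene-1-carbaldehyde | O=CC1=C(C)CC[C@@]1(O[Si](CC)(CC)CC)C(C)C | intermediate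
7 | 1-chloro-3-methylbut-2-ene (prenyl chloride) | CC(C)=CCCl | starting material
8 | prenylmagnesium chloride, not isolated | CC(C)=CC[Mg]Cl | intermediate
9 | 2,2-dimethyl-1-[2-methyl-5-(propan-2-yl)-5-(triethylsilyloxy)cyclopent-1-en-1-yl]but-3-en-1-ol, C4 as in 1, both C6 epimers | C=CC(C)(C)C(O)C1=C(C)CC[C@@]1(O[Si](CC)(CC)CC)C(C)C | intermediate
10 | 2-(1-hydroxy-2,2-dimethylbut-3-en-1-yl)-3-methyl-1-(propan-2-yl)cyclopent-2-en-1-ol, C4 as in 1 | C=CC(C)(C)C(O)C1=C(C)CC[C@@]1(O)C(C)C | intermediate
11 | dipotassium enolate alkoxide from the oxy-Cope shift, not isolated | [K+].[K+].[O-]C=C1[C@](C)(CC=C(C)C)CC[C@@]1([O-])C(C)C | intermediate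
12 | C5-epimeric hydroxy aldehyde (formyl trans to prenyl and to C4–OH), not isolated | O=C[C@H]1[C@](C)(CC=C(C)C)CC[C@@]1(O)C(C)C | intermediate
13 | 2-hydroxy-5-methyl-5-(3-methylbut-2-en-1-yl)-2-(propan-2-yl)cyclopentane-1-carbaldehyde, formyl/OH/prenyl cis | O=C[C@@H]1[C@](C)(CC=C(C)C)CC[C@@]1(O)C(C)C | intermediate
14 | triethylsilyl ether of 13 | O=C[C@@H]1[C@](C)(CC=C(C)C)CC[C@@]1(O[Si](CC)(CC)CC)C(C)C | intermediate
15 | cis-fused 3a-methyl-2-(prop-1-en-2-yl)-6-(propan-2-yl)-6-(triethylsilyloxy)octahydropentalen-1-ol, C6 and C9 as formed | OC1C(C(C)=C)C[C@]2(C)CC[C@@](O[Si](CC)(CC)CC)(C(C)C)[C@H]12 | intermediate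
16 | cis-diquinane ketone with C9 isopropenyl group (key-step precursor) | O=C1[C@@H](C(C)=C)C[C@]2(C)CC[C@@](O[Si](CC)(CC)CC)(C(C)C)[C@H]12 | intermediate
17 | cis-fused hydroazulen-6-one with C8=C9 alkene (key-step product) | O=C1CC(C)=CC[C@]2(C)CC[C@@](O[Si](CC)(CC)CC)(C(C)C)[C@H]12 | intermediate
18 | cis-fused conjugated hydroazulenone, C7=C8 | O=C1C=C(C)CC[C@]2(C)CC[C@@](O[Si](CC)(CC)CC)(C(C)C)[C@H]12 | intermediate
19 | cis-fused allylic alcohol, C6–OH trans to H5 | O[C@@H]1C=C(C)CC[C@]2(C)CC[C@@](O[Si](CC)(CC)CC)(C(C)C)[C@H]12 | intermediate
20 | isovanillic acid (3-hydroxy-4-methoxybenzoic acid) | COc1ccc(C(=O)O)cc1O | starting material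
21 | tert-butyldimethylsilyl 3-(tert-butyldimethylsilyloxy)-4-methoxybenzoate, not isolated | COc1ccc(C(=O)O[Si](C)(C)C(C)(C)C)cc1O[Si](C)(C)C(C)(C)C | intermediate
22 | 3-(tert-butyldimethylsilyloxy)-4-methoxybenzoic acid | COc1ccc(C(=O)O)cc1O[Si](C)(C)C(C)(C)C | intermediate
23 | mixed anhydride of 22 with 2,4,6-trichlorobenzoic acid, not isolated | COc1ccc(C(=O)OC(=O)c2c(Cl)cc(Cl)cc2Cl)cc1O[Si](C)(C)C(C)(C)C | intermediate
24 | bis-silylated ester | COc1ccc(C(=O)O[C@@H]2C=C(C)CC[C@]3(C)CC[C@@](O[Si](CC)(CC)CC)(C(C)C)[C@H]23)cc1O[Si](C)(C)C(C)(C)C | intermediate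
25 | (3R,3aS,4R,8aR)-3-hydroxy-6,8a-dimethyl-3-(propan-2-yl)-1,2,3,3a,4,7,8,8a-octahydroazulen-4-yl 3-hydroxy-4-methoxybenzoate | COc1ccc(C(=O)O[C@@H]2C=C(C)CC[C@]3(C)CC[C@@](O)(C(C)C)[C@H]23)cc1O | target

**Step count and risks**

Total step count: 15 (14 in the main line and 1 for the acid 22).
Longest linear sequence: 14 steps (steps 1–12, 14 and 15, from 1).

Steps most likely to fail:

1. Step 10. The photostationary state may lie far on the side of 16, or the acyl/allyl radical pair may lose CO, or the excited ketone may abstract the isopropyl methine hydrogen (Norrish type 2), faster than the pair recombines at C7. Fallback, setting out from 14 and coming back at 17: the seven-membered ring is closed by olefin metathesis instead of by the acyl shift. Aldehyde 14 is treated with 2-methylallylmagnesium chloride (THF, −78 °C), which forms the C6–C7 bond and gives the homoallylic alcohol F1. Ring-closing metathesis between the 2-methylallyl alkene and the prenyl alkene (second-generation Hoveyda–Grubbs catalyst, toluene, 80 °C, loss of 2-methylpropene) forms C8=C9 and gives the cycloheptenol F2. Dess–Martin oxidation of F2 gives 17.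

2. Step 6. The bis-alkoxide may fragment to the enal and a prenyl anion that recombines at the wrong terminus, or potassium bridging of the two alkoxides may erode the facial selectivity at C1. Fallback, setting out from 9 and coming back at 13: the [3,3] shift is run as a neutral thermal siloxy-Cope rearrangement, without any alkoxide. The C6 hydroxyl of 9 is silylated (TMSCl, imidazole, DMF) to the bis-silyl ether F3. Heating (o-dichlorobenzene, 200 °C, sealed tube) gives the trimethylsilyl enol ether F4. TBAF buffered with AcOH removes both silyl groups, and the resulting mixture of 12 and 13 is equilibrated with Et3N in MeOH as in step 6 to rejoin at 13.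

3. Step 12. Facial selectivity may be poor or reversed, with hydride delivered from the face of ring A. Fallback, setting out from 18 and coming back at 24: the wrong epimer is used productively by an esterification that inverts C6. If reduction of 18 gives mainly the C6-epimeric allylic alcohol F5, this alcohol is coupled with acid 22 under Mitsunobu conditions (PPh3, DIAD, toluene, 0 °C to rt). The ester forms with inversion at C6 and gives 24 directly, in place of step 14.

**Further compounds**

F1 | step 10 | 2-methylallyl carbinol from 14 (C6 epimers), 3-methyl-1-[5-methyl-5-(3-methylbut-2-en-1-yl)-2-(propan-2-yl)-2-(triethylsilyloxy)cyclopentyl]but-3-en-1-ol | C=C(C)CC(O)[C@@H]1[C@](C)(CC=C(C)C)CC[C@@]1(O[Si](CC)(CC)CC)C(C)C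
F2 | step 10 | cis-fused cycloheptenol with C8=C9 alkene (C6 epimers) | OC1CC(C)=CC[C@]2(C)CC[C@@](O[Si](CC)(CC)CC)(C(C)C)[C@H]12
F3 | step 6 | C6 trimethylsilyl ether of 9 | C=CC(C)(C)C(O[Si](C)(C)C)C1=C(C)CC[C@@]1(O[Si](CC)(CC)CC)C(C)C
F4 | step 6 | trimethylsilyl enol ether of the C4-silylated aldehyde | C[Si](C)(C)OC=C1[C@](C)(CC=C(C)C)CC[C@@]1(O[Si](CC)(CC)CC)C(C)C
F5 | step 12 | C6 epimer of 19 | O[C@H]1C=C(C)CC[C@]2(C)CC[C@@](O[Si](CC)(CC)CC)(C(C)C)[C@H]12
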